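**Retrosynthetic overview**

1. Both tetrahydropyran rings are closed last, together, by Williamson formation of the C2–O–C6 ether bonds of hexaol 41. Each C2 carbinol comes from a C2 ketone by hydroxyl-directed syn reduction.
2. Each (Z)-trisubstituted alkene unit is assembled in one flask from four components: a hydrazone azaenolate (C3), a vinylphosphonium salt (C4–C5), an aldehyde (the exocyclic CH) and formaldehyde (C6). The left unit uses 4,4-dimethoxybutanal; the right unit (key step) uses the left-hand aldehyde 33.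
3. Enabling feature: in each tetrahydropyran, C5 is the fully substituted carbon of a (Z)-2-substituted allylic ether, flanked by C4H2 and by the oxygen-bearing C6H2 that lies cis to the alkene chain. C5 can therefore be an ylide carbon that receives C4, C6 and the olefinic carbon. C2 lies 1,3 to the cyclopentanol oxygen, so it can be carried as a ketone whose methyl group becomes C3.
4. The two cyclopentyl methyl ketones 14 and 23 differ only at the isopropenyl carbon. They come from the two enantiomers of one racemic trans-2-hydroxy-3-isopropenylcyclopentanone, one used directly and the other after inversion at the carbinol.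
5. Ring order: the cyclopentane rings are bought as cyclopentenone; the two tetrahydropyrans are formed in the final step.

Key step: step 19

Assumption: the lipase in steps 3 and 4 is taken to acylate the (2S,3S)-enantiomer (larger substituent on the C3 side); if it prefers the other enantiomer, the acetate and the residual alcohol exchange roles and the methanolysis step moves to the other branch. Hydrazone C=N geometry is drawn E and has no stereochemical consequence.

**Route**

Step 1
Reactants: 1 cyclopent-2-en-1-one; 2 isopropenylmagnesium bromide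
Product: 3 racemic trimethyl{[3-(prop-1-en-2-yl)cyclopent-1-en-1-yl]oxy}silane
Conditions: CuBr·SMe2 (5 mol %), Me3SiCl, THF, −78 °C; Et3N quench
Reagents that add atoms: chlorotrimethylsilane, C[Si](C)(C)Cl
Why: Copper-catalysed conjugate addition of the alkenyl Grignard reagent with in situ O-silylation should trap the regiodefined enolate as its silyl enol ether; the single stereocentre forms racemic.

Step 2
Reactants: 3 racemic silyl enol ether
Product: 5 racemic trans-2-hydroxy-3-(prop-1-en-2-yl)cyclopentan-1-one, via silyloxy ketone 4 (not isolated)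
Conditions: mCPBA (1.0 equiv), NaHCO3, CH2Cl2, −20 °C; then citric acid (cat.), MeOH, 0 °C
Reagents that add atoms: mCPBA, O=C(OO)c1cccc(Cl)c1
Why: Rubottom oxidation: the silyl enol ether should be epoxidised far faster than the isopropenyl group and anti to the C3 substituent, so silyl migration and methanolysis give the trans α-hydroxy ketone.

Step 3
Reactants: 5 racemic trans-2-hydroxy-3-(prop-1-en-2-yl)cyclopentan-1-one
Product: 6 (1S,5S)-2-oxo-5-(prop-1-en-2-yl)cyclopentyl acetate
Conditions: Burkholderia cepacia lipase (Amano PS), vinyl acetate, MTBE, 30 °C, stopped just short of half conversion; chromatography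
Reagents that add atoms: vinyl acetate, C=COC(C)=O
Why: Lipase-catalysed kinetic resolution by enantioselective acylation (Kazlauskas rule) should acetylate only the fast (2S,3S)-enantiomer, and stopping before half conversion keeps the acetate enantiopure.

Step 4
Reactants: 5 racemic trans-2-hydroxy-3-(prop-1-en-2-yl)cyclopentan-1-one
Product: 7 (2R,3R)-2-hydroxy-3-(prop-1-en-2-yl)cyclopentan-1-one
Conditions: Burkholderia cepacia lipase (Amano PS), vinyl acetate, MTBE, 30 °C, run just past half conversion; chromatography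
Reagents that add atoms: none
Why: The same lipase-catalysed kinetic resolution, carried past half conversion, should consume all of the fast (2S,3S)-enantiomer as its acetate and leave the slow (2R,3R)-alcohol enantiopure; the alcohol fraction recovered from step 3 can be added to the feed, so both enantiomers of 5 are used.

Step 5
Reactants: 6 (1S,5S)-2-oxo-5-(prop-1-en-2-yl)cyclopentyl acetate
Product: 8 (2S,3S)-2-hydroxy-3-(prop-1-en-2-yl)cyclopentan-1-one
Conditions: K2CO3 (cat.), MeOH, 0 °C
Reagents that add atoms: none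
Why: Base-catalysed methanolysis of the α-acetoxy ketone; the trans isomer is the thermodynamic one, so the carbinol centre is not at risk.

Step 6
Reactants: 8 (2S,3S)-2-hydroxy-3-(prop-1-en-2-yl)cyclopentan-1-one
Product: 9 (2S,3S)-2-[(tert-butyldimethylsilyl)oxy]-3-(prop-1-en-2-yl)cyclopentan-1-one
Conditions: TBSOTf, 2,6-lutidine, CH2Cl2, −78 °C
Reagents that add atoms: tert-butyldimethylsilyl trifluoromethanesulfonate, CC(C)(C)[Si](C)(C)OS(=O)(=O)C(F)(F)F
Why: Silyl triflate silylation of a hindered secondary alcohol under non-epimerising conditions.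

Step 7
Reactants: 9 silyloxy ketone
Product: 10 (4S,5S)-5-[(tert-butyldimethylsilyl)oxy]-4-(prop-1-en-2-yl)cyclopent-1-en-1-yl trifluoromethanesulfonate
Conditions: KN(SiMe3)2, PhNTf2, THF, −78 °C
Reagents that add atoms: N-phenylbis(trifluoromethanesulfonimide), O=S(=O)(N(c1ccccc1)S(=O)(=O)C(F)(F)F)C(F)(F)F
Why: Kinetic deprotonation at the unhindered C5 methylene (not at the silyloxy-bearing carbon) and O-triflation should give the less substituted enol triflate.

Step 8
Reactants: 10 enol triflate; 11 tributyl(1-ethoxyvinyl)stannane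
Product: 13 1-[(4S,5S)-5-[(tert-butyldimethylsilyl)oxy]-4-(prop-1-en-2-yl)cyclopent-1-en-1-yl]ethan-1-one, via ethoxy diene 12 (not isolated)
Conditions: Pd(PPh3)4 (5 mol %), LiCl, THF, 65 °C; then 1 M HCl, THF, 0 °C
Reagents that add atoms: water, O
Why: Stille coupling of the alkenyl triflate with the acyl-anion-equivalent stannane, then enol ether hydrolysis, gives the methyl enone.

Step 9
Reactants: 13 methyl enone
Product: 14 1-[(1S,2S,3S)-2-[(tert-butyldimethylsilyl)oxy]-3-(prop-1-en-2-yl)cyclopentyl]ethan-1-one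
Conditions: [(Ph3P)CuH]6 (0.4 equiv), benzene, H2O (3 equiv), 20 °C; then DBU (0.1 equiv), CH2Cl2, 20 °C
Reagents that add atoms: none
Why: Copper hydride conjugate reduction should leave the isopropenyl group untouched, and base equilibration of the epimerisable acetyl-bearing carbon places the acetyl group trans to the adjacent silyloxy group (thermodynamic control).

Step 10
Reactants: 14 methyl ketone
Product: 15 (E)-N,N-dimethylhydrazone of 14, i.e. 2-{1-[(1R,2S,3S)-2-[(tert-butyldimethylsilyl)oxy]-3-(prop-1-en-2-yl)cyclopentyl]ethylidene}-1,1-dimethylhydrazine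
Conditions: Me2NNH2 (excess), AcOH (cat.), EtOH, 60 °C
Reagents that add atoms: 1,1-dimethylhydrazine, CN(C)N
Why: Hydrazone condensation masks the ketone against organolithium reagents and allows regioselective metalation of its methyl group.

Step 11
Reactants: 7 (2R,3R)-2-hydroxy-3-(prop-1-en-2-yl)cyclopentan-1-one
Product: 18 (2S,3R)-2-hydroxy-3-(prop-1-en-2-yl)cyclopentan-1-one, via triflate 16 (not isolated), via nitrite ester 17 (not isolated)
Conditions: Tf2O, pyridine, CH2Cl2, −30 °C; then NaNO2, DMF, 20 °C; aqueous work-up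
Reagents that add atoms: sodium nitrite, [Na+].[O-]N=O
Why: Lattrell–Dax inversion: the α-keto triflate should undergo SN2 displacement by nitrite oxygen under non-basic conditions and the nitrite ester hydrolyses on work-up, inverting the carbinol to the cis hydroxy ketone.

Step 12
Reactants: 18 (2S,3R)-2-hydroxy-3-(prop-1-en-2-yl)cyclopentan-1-one
Product: 19 (2S,3R)-2-[(tert-butyldimethylsilyl)oxy]-3-(prop-1-en-2-yl)cyclopentan-1-one
Conditions: TBSOTf, 2,6-lutidine, CH2Cl2, −78 °C
Reagents that add atoms: tert-butyldimethylsilyl trifluoromethanesulfonate, CC(C)(C)[Si](C)(C)OS(=O)(=O)C(F)(F)F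
Why: Fast non-basic silylation should protect the cis α-hydroxy ketone before it can epimerise.

Step 13
Reactants: 19 silyloxy ketone
Product: 20 (4R,5S)-5-[(tert-butyldimethylsilyl)oxy]-4-(prop-1-en-2-yl)cyclopent-1-en-1-yl trifluoromethanesulfonate
Conditions: KN(SiMe3)2, PhNTf2, THF, −78 °C
Reagents that add atoms: N-phenylbis(trifluoromethanesulfonimide), O=S(=O)(N(c1ccccc1)S(=O)(=O)C(F)(F)F)C(F)(F)F
Why: Kinetic enolisation toward the methylene side, as in step 7, also removes the carbonyl next to the inverted carbinol, which is thereafter configurationally safe.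

Step 14
Reactants: 20 enol triflate; 11 tributyl(1-ethoxyvinyl)stannane
Product: 22 1-[(4R,5S)-5-[(tert-butyldimethylsilyl)oxy]-4-(prop-1-en-2-yl)cyclopent-1-en-1-yl]ethan-1-one, via ethoxy diene 21 (not isolated)
Conditions: Pd(PPh3)4 (5 mol %), LiCl, THF, 65 °C; then 1 M HCl, THF, 0 °C
Reagents that add atoms: water, O
Why: Stille coupling and enol ether hydrolysis, as in step 8.

Step 15
Reactants: 22 methyl enone
Product: 23 1-[(1S,2S,3R)-2-[(tert-butyldimethylsilyl)oxy]-3-(prop-1-en-2-yl)cyclopentyl]ethan-1-one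
Conditions: [(Ph3P)CuH]6 (0.4 equiv), benzene, H2O (3 equiv), 20 °C; then DBU (0.1 equiv), CH2Cl2, 20 °C
Reagents that add atoms: none
Why: Copper hydride conjugate reduction and equilibration should again place the acetyl group trans to the silyloxy group, which here is cis to the isopropenyl group.

Step 16
Reactants: 23 methyl ketone
Product: 24 (E)-N,N-dimethylhydrazone of 23, i.e. 2-{1-[(1R,2S,3R)-2-[(tert-butyldimethylsilyl)oxy]-3-(prop-1-en-2-yl)cyclopentyl]ethylidene}-1,1-dimethylhydrazine
Conditions: Me2NNH2 (excess), AcOH (cat.), EtOH, 60 °C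
Reagents that add atoms: 1,1-dimethylhydrazine, CN(C)N
Why: Hydrazone condensation, as in step 10.

Step 17
Reactants: 24 left-hand hydrazone; 25 triphenyl(vinyl)phosphonium bromide; 26 4,4-dimethoxybutanal; 27 formaldehyde (monomer from cracked paraformaldehyde)
Product: 32 (2Z)-2-{(3E)-3-(2,2-dimethylhydrazinylidene)-3-[(1R,2S,3R)-2-[(tert-butyldimethylsilyl)oxy]-3-(prop-1-en-2-yl)cyclopentyl]propyl}-6,6-dimethoxyhex-2-en-1-ol, via lithium azaenolate 28 (not isolated), via phosphonium ylide 29 (not isolated), via lithiobetaine 30 (not isolated), via β-oxido ylide 31 (not isolated)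
Conditions: LiN(iPr)2, THF, 0 °C; 25, −78 → 0 °C; 26, −78 °C; PhLi (1.1 equiv), −78 → −30 °C; 27 (excess), −30 → 20 °C
Reagents that add atoms: none
Why: Proposed new method: the methyl-derived azaenolate of 24 should add through carbon to the β-carbon of vinylphosphonium salt 25 (closest known: additions of enolates to vinylphosphonium salts and Michael additions of metalated hydrazones) to give ylide 29 directly, which then enters the known Wittig–Schlosser β-oxido ylide hydroxymethylation, where formaldehyde is delivered cis to the aldehyde-derived chain and so fixes the (Z)-alkene.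

Step 18
Reactants: 32 acetal
Product: 33 (4Z,8E)-8-(2,2-dimethylhydrazinylidene)-5-(hydroxymethyl)-8-[(1R,2S,3R)-2-[(tert-butyldimethylsilyl)oxy]-3-(prop-1-en-2-yl)cyclopentyl]oct-4-enal
Conditions: LiBF4, MeCN/H2O (98:2), 20 °C
Reagents that add atoms: water, O
Why: Lewis-acid-assisted hydrolysis of the dimethyl acetal under near-neutral conditions should leave the hydrazone, silyl ether and alkenes untouched.

Step 19
Reactants: 15 right-hand hydrazone; 25 triphenyl(vinyl)phosphonium bromide; 33 left-hand aldehyde; 27 formaldehyde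
Product: 38 (2Z,6Z)-2-{(3E)-3-(2,2-dimethylhydrazinylidene)-3-[(1R,2S,3S)-2-[(tert-butyldimethylsilyl)oxy]-3-(prop-1-en-2-yl)cyclopentyl]propyl}-7-{(3E)-3-(2,2-dimethylhydrazinylidene)-3-[(1R,2S,3R)-2-[(tert-butyldimethylsilyl)oxy]-3-(prop-1-en-2-yl)cyclopentyl]propyl}octa-2,6-diene-1,8-diol, via lithium azaenolate 34 (not isolated), via phosphonium ylide 35 (not isolated), via lithiobetaine 36 (not isolated), via β-oxido ylide 37 (not isolated)
Conditions: LiN(iPr)2, THF, 0 °C; 25, −78 → 0 °C; 33, −78 °C; PhLi (2.1 equiv), −78 → −30 °C; 27 (excess), −30 → 20 °C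
Reagents that add atoms: none
Why: Proposed new method: LiN(iPr)2 should metalate the methyl group of hydrazone 15, and the azaenolate carbon should add to the β-carbon of vinylphosphonium salt 25 to give the non-stabilised ylide 35 without further base; this makes the future C3–C4 bond. Ylide 35 should add to aldehyde 33 at −78 °C to give lithiobetaine 36; PhLi then removes the proton next to phosphorus (a second equivalent goes to the free hydroxyl of 33, which should not quench the ylide beforehand because an alkylidenephosphorane is a weaker base than an alkoxide), and β-oxido ylide 37 is hydroxymethylated by formaldehyde at the ylide carbon, making the future C5–C6 bond, before Ph3P=O is lost from the first-formed oxido group. The closest known reaction types are the addition of enolates to vinylphosphonium salts with in situ Wittig reaction and the Wittig–Schlosser β-oxido ylide synthesis of (Z)-2-substituted allylic alcohols from an ylide, an aldehyde and formaldehyde. No ring is closed here (the tetrahydropyran closes in step 23 by 6-exo-tet etherification) and no stereocentre is formed; the new stereo-element is the alkene, whose (Z)-geometry (hydroxymethyl cis to the aldehyde-derived chain) is set by the face on which the electrophile enters the β-oxido ylide. The step needs C- over N-alkylation and methyl over methine metalation, both typical of dimethylhydrazone azaenolates; it also needs PhLi to deprotonate and not add, which the hydrazone mask secures because no carbonyl other than the consumed aldehyde is present.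

Step 20
Reactants: 38 bis-hydrazone diol
Product: 39 (2Z,6Z)-2-{3-oxo-3-[(1S,2S,3S)-2-[(tert-butyldimethylsilyl)oxy]-3-(prop-1-en-2-yl)cyclopentyl]propyl}-7-{3-oxo-3-[(1S,2S,3R)-2-[(tert-butyldimethylsilyl)oxy]-3-(prop-1-en-2-yl)cyclopentyl]propyl}octa-2,6-diene-1,8-diol
Conditions: CuCl2 (2.2 equiv), THF/aqueous phosphate buffer (pH 7), 20 °C
Reagents that add atoms: water, O
Why: Copper-chloride-promoted hydrolysis of N,N-dimethylhydrazones at neutral pH should free both ketones without touching silyl ethers or alkenes.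

Step 21
Reactants: 39 bis-silyl diketone
Product: 40 (2Z,6Z)-2-{3-[(1S,2S,3S)-2-hydroxy-3-(prop-1-en-2-yl)cyclopentyl]-3-oxopropyl}-7-{3-[(1S,2S,3R)-2-hydroxy-3-(prop-1-en-2-yl)cyclopentyl]-3-oxopropyl}octa-2,6-diene-1,8-diol
Conditions: HF·pyridine, pyridine, THF, 0 → 20 °C
Reagents that add atoms: none
Why: Buffered fluoride desilylation avoids the basic conditions that could trigger retro-aldol opening of the β-hydroxy ketones.

Step 22
Reactants: 40 tetrahydroxy diketone
Product: 41 (2Z,6Z)-2-{(3R)-3-hydroxy-3-[(1R,2S,3S)-2-hydroxy-3-(prop-1-en-2-yl)cyclopentyl]propyl}-7-{(3R)-3-hydroxy-3-[(1R,2S,3R)-2-hydroxy-3-(prop-1-en-2-yl)cyclopentyl]propyl}octa-2,6-diene-1,8-diol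
Conditions: Et2BOMe, THF/MeOH (4:1), −78 °C; NaBH4; then repeated MeOH co-evaporation
Reagents that add atoms: none
Why: Narasaka–Prasad reduction: each β-hydroxy ketone forms a boron chelate with the cyclopentanol oxygen and external hydride should give the 1,3-syn diol, which is the (R) configuration needed at C2 of both tetrahydropyrans.

Step 23
Reactants: 41 hexaol
Product: 43 CNP0267443.2 (target), via bis(allylic chloride) 42 (not isolated)
Conditions: MsCl (2.2 equiv), LiCl, 2,4,6-collidine, DMF, 0 °C; aqueous work-up; then NaH, THF, 0 → 20 °C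
Reagents that add atoms: none
Why: The two primary allylic hydroxyls should be converted selectively into allylic chlorides without allylic shift, and each C2 alkoxide then closes its tetrahydropyran by 6-exo-tet Williamson etherification at the primary carbon, so no stereocentre or alkene geometry is touched.

**Compound list**

1 | cyclopent-2-en-1-one | O=C1C=CCC1 | starting material
2 | isopropenylmagnesium bromide | C=C(C)[Mg]Br | starting material
3 | racemic trimethyl{[3-(prop-1-en-2-yl)cyclopent-1-en-1-yl]oxy}silane | C[Si](C)(C)OC1=CC(C(=C)C)CC1 | intermediate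
4 | racemic trans-3-(prop-1-en-2-yl)-2-[(trimethylsilyl)oxy]cyclopentan-1-one (one enantiomer drawn) | O=C1CC[C@@H](C(=C)C)[C@@H]1O[Si](C)(C)C | intermediate
5 | racemic trans-2-hydroxy-3-(prop-1-en-2-yl)cyclopentan-1-one (one enantiomer drawn) | O=C1CC[C@@H](C(=C)C)[C@@H]1O | intermediate
6 | (1S,5S)-2-oxo-5-(prop-1-en-2-yl)cyclopentyl acetate | O=C1CC[C@@H](C(=C)C)[C@@H]1OC(C)=O | intermediate
7 | (2R,3R)-2-hydroxy-3-(prop-1-en-2-yl)cyclopentan-1-one | O=C1CC[C@H](C(=C)C)[C@H]1O | intermediate
8 | (2S,3S)-2-hydroxy-3-(prop-1-en-2-yl)cyclopentan-1-one | O=C1CC[C@@H](C(=C)C)[C@@H]1O | intermediate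
9 | (2S,3S)-2-[(tert-butyldimethylsilyl)oxy]-3-(prop-1-en-2-yl)cyclopentan-1-one | O=C1CC[C@@H](C(=C)C)[C@@H]1O[Si](C)(C)C(C)(C)C | intermediate
10 | (4S,5S)-5-[(tert-butyldimethylsilyl)oxy]-4-(prop-1-en-2-yl)cyclopent-1-en-1-yl trifluoromethanesulfonate | FC(F)(F)S(=O)(=O)OC1=CC[C@@H](C(=C)C)[C@@H]1O[Si](C)(C)C(C)(C)C | intermediate
11 | tributyl(1-ethoxyvinyl)stannane | CCCC[Sn](CCCC)(CCCC)C(=C)OCC | starting material
12 | tert-butyl{[(1S,5S)-2-(1-ethoxyethenyl)-5-(prop-1-en-2-yl)cyclopent-2-en-1-yl]oxy}dimethylsilane | CCOC(=C)C1=CC[C@@H](C(=C)C)[C@@H]1O[Si](C)(C)C(C)(C)C | intermediate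
13 | 1-[(4S,5S)-5-[(tert-butyldimethylsilyl)oxy]-4-(prop-1-en-2-yl)cyclopent-1-en-1-yl]ethan-1-one | CC(=O)C1=CC[C@@H](C(=C)C)[C@@H]1O[Si](C)(C)C(C)(C)C | intermediate
14 | 1-[(1S,2S,3S)-2-[(tert-butyldimethylsilyl)oxy]-3-(prop-1-en-2-yl)cyclopentyl]ethan-1-one | CC(=O)[C@H]1CC[C@@H](C(=C)C)[C@@H]1O[Si](C)(C)C(C)(C)C | intermediate
15 | (E)-N,N-dimethylhydrazone of 14 (cyclopentyl 1R,2S,3S) | C/C(=N\N(C)C)[C@H]1CC[C@@H](C(=C)C)[C@@H]1O[Si](C)(C)C(C)(C)C | intermediate
16 | (1R,5R)-2-oxo-5-(prop-1-en-2-yl)cyclopentyl trifluoromethanesulfonate | O=C1CC[C@H](C(=C)C)[C@H]1OS(=O)(=O)C(F)(F)F | intermediate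
17 | (1S,5R)-2-oxo-5-(prop-1-en-2-yl)cyclopentyl nitrite | O=C1CC[C@H](C(=C)C)[C@@H]1ON=O | intermediate
18 | (2S,3R)-2-hydroxy-3-(prop-1-en-2-yl)cyclopentan-1-one | O=C1CC[C@H](C(=C)C)[C@@H]1O | intermediate
19 | (2S,3R)-2-[(tert-butyldimethylsilyl)oxy]-3-(prop-1-en-2-yl)cyclopentan-1-one | O=C1CC[C@H](C(=C)C)[C@@H]1O[Si](C)(C)C(C)(C)C | intermediate
20 | (4R,5S)-5-[(tert-butyldimethylsilyl)oxy]-4-(prop-1-en-2-yl)cyclopent-1-en-1-yl trifluoromethanesulfonate | FC(F)(F)S(=O)(=O)OC1=CC[C@H](C(=C)C)[C@@H]1O[Si](C)(C)C(C)(C)C | intermediate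
21 | tert-butyl{[(1S,5R)-2-(1-ethoxyethenyl)-5-(prop-1-en-2-yl)cyclopent-2-en-1-yl]oxy}dimethylsilane | CCOC(=C)C1=CC[C@H](C(=C)C)[C@@H]1O[Si](C)(C)C(C)(C)C | intermediate
22 | 1-[(4R,5S)-5-[(tert-butyldimethylsilyl)oxy]-4-(prop-1-en-2-yl)cyclopent-1-en-1-yl]ethan-1-one | CC(=O)C1=CC[C@H](C(=C)C)[C@@H]1O[Si](C)(C)C(C)(C)C | intermediate
23 | 1-[(1S,2S,3R)-2-[(tert-butyldimethylsilyl)oxy]-3-(prop-1-en-2-yl)cyclopentyl]ethan-1-one | CC(=O)[C@H]1CC[C@H](C(=C)C)[C@@H]1O[Si](C)(C)C(C)(C)C | intermediate
24 | (E)-N,N-dimethylhydrazone of 23 (cyclopentyl 1R,2S,3R) | C/C(=N\N(C)C)[C@H]1CC[C@H](C(=C)C)[C@@H]1O[Si](C)(C)C(C)(C)C | intermediate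
25 | triphenyl(vinyl)phosphonium bromide | C=C[P+](c1ccccc1)(c1ccccc1)c1ccccc1.[Br-] | starting material
26 | 4,4-dimethoxybutanal | COC(OC)CCC=O | starting material
27 | formaldehyde (from paraformaldehyde) | C=O | starting material
28 | lithium azaenolate of 24 (metalated at the methyl carbon) | [Li]N(N(C)C)C(=C)[C@H]1CC[C@H](C(=C)C)[C@@H]1O[Si](C)(C)C(C)(C)C | intermediate
29 | ylide Ph3P=CH–CH2–CH2–C(=N–NMe2)–(left cyclopentyl) | c1ccccc1P(c1ccccc1)(c1ccccc1)=CCC/C(=N\N(C)C)[C@H]1CC[C@H](C(=C)C)[C@@H]1O[Si](C)(C)C(C)(C)C | intermediate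
30 | betaine of 29 with 26 (lithium bromide adduct, drawn as zwitterion; new centres undefined) | COC(OC)CCC([O-])C(CC/C(=N\N(C)C)[C@H]1CC[C@H](C(=C)C)[C@@H]1O[Si](C)(C)C(C)(C)C)[P+](c1ccccc1)(c1ccccc1)c1ccccc1 | intermediate
31 | β-oxido ylide from 30 (lithium alkoxide) | COC(OC)CCC(O[Li])C(CC/C(=N\N(C)C)[C@H]1CC[C@H](C(=C)C)[C@@H]1O[Si](C)(C)C(C)(C)C)=P(c1ccccc1)(c1ccccc1)c1ccccc1 | intermediate
32 | (2Z)-2-{(3E)-3-(2,2-dimethylhydrazinylidene)-3-[(1R,2S,3R)-2-[(tert-butyldimethylsilyl)oxy]-3-(prop-1-en-2-yl)cyclopentyl]propyl}-6,6-dimethoxyhex-2-en-1-ol | COC(OC)CC/C=C(\CO)CC/C(=N\N(C)C)[C@H]1CC[C@H](C(=C)C)[C@@H]1O[Si](C)(C)C(C)(C)C | intermediate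
33 | (4Z,8E)-8-(2,2-dimethylhydrazinylidene)-5-(hydroxymethyl)-8-[(1R,2S,3R)-2-[(tert-butyldimethylsilyl)oxy]-3-(prop-1-en-2-yl)cyclopentyl]oct-4-enal | O=CCC/C=C(\CO)CC/C(=N\N(C)C)[C@H]1CC[C@H](C(=C)C)[C@@H]1O[Si](C)(C)C(C)(C)C | intermediate
34 | lithium azaenolate of 15 (metalated at the methyl carbon) | [Li]N(N(C)C)C(=C)[C@H]1CC[C@@H](C(=C)C)[C@@H]1O[Si](C)(C)C(C)(C)C | intermediate
35 | ylide Ph3P=CH–CH2–CH2–C(=N–NMe2)–(right cyclopentyl) | c1ccccc1P(c1ccccc1)(c1ccccc1)=CCC/C(=N\N(C)C)[C@H]1CC[C@@H](C(=C)C)[C@@H]1O[Si](C)(C)C(C)(C)C | intermediate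
36 | betaine of 35 with 33 (drawn as zwitterion; new centres undefined) | [O-]C(CC/C=C(\CO)CC/C(=N\N(C)C)[C@H]1CC[C@H](C(=C)C)[C@@H]1O[Si](C)(C)C(C)(C)C)C(CC/C(=N\N(C)C)[C@H]1CC[C@@H](C(=C)C)[C@@H]1O[Si](C)(C)C(C)(C)C)[P+](c1ccccc1)(c1ccccc1)c1ccccc1 | intermediate
37 | β-oxido ylide from 36 (dilithium dialkoxide) | [Li]OC(CC/C=C(\CO[Li])CC/C(=N\N(C)C)[C@H]1CC[C@H](C(=C)C)[C@@H]1O[Si](C)(C)C(C)(C)C)C(CC/C(=N\N(C)C)[C@H]1CC[C@@H](C(=C)C)[C@@H]1O[Si](C)(C)C(C)(C)C)=P(c1ccccc1)(c1ccccc1)c1ccccc1 | intermediate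
38 | (2Z,6Z)-octa-2,6-diene-1,8-diol carrying at C2 the 3-(dimethylhydrazinylidene)-3-[(1R,2S,3S)-silyloxycyclopentyl]propyl arm and at C7 the 3-(dimethylhydrazinylidene)-3-[(1R,2S,3R)-silyloxycyclopentyl]propyl arm | OC/C(CC/C(=N\N(C)C)[C@H]1CC[C@@H](C(=C)C)[C@@H]1O[Si](C)(C)C(C)(C)C)=C\CC/C=C(\CO)CC/C(=N\N(C)C)[C@H]1CC[C@H](C(=C)C)[C@@H]1O[Si](C)(C)C(C)(C)C | intermediate
39 | the corresponding bis-silyl diketone (cyclopentyls 1S,2S,3S and 1S,2S,3R) | OC/C(CCC(=O)[C@H]1CC[C@@H](C(=C)C)[C@@H]1O[Si](C)(C)C(C)(C)C)=C\CC/C=C(\CO)CCC(=O)[C@H]1CC[C@H](C(=C)C)[C@@H]1O[Si](C)(C)C(C)(C)C | intermediate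
40 | the corresponding tetrahydroxy diketone | OC/C(CCC(=O)[C@H]1CC[C@@H](C(=C)C)[C@@H]1O)=C\CC/C=C(\CO)CCC(=O)[C@H]1CC[C@H](C(=C)C)[C@@H]1O | intermediate
41 | (2Z,6Z)-2-{(3R)-3-hydroxy-3-[(1R,2S,3S)-2-hydroxy-3-(prop-1-en-2-yl)cyclopentyl]propyl}-7-{(3R)-3-hydroxy-3-[(1R,2S,3R)-2-hydroxy-3-(prop-1-en-2-yl)cyclopentyl]propyl}octa-2,6-diene-1,8-diol | OC/C(CC[C@H]([C@H]1CC[C@@H](C(=C)C)[C@@H]1O)O)=C\CC/C=C(\CO)CC[C@H]([C@H]1CC[C@H](C(=C)C)[C@@H]1O)O | intermediate
42 | the 1,8-dichloride of 41 (both primary allylic hydroxyls replaced by chlorine) | ClC/C(CC[C@H]([C@H]1CC[C@@H](C(=C)C)[C@@H]1O)O)=C\CC/C=C(\CCl)CC[C@H]([C@H]1CC[C@H](C(=C)C)[C@@H]1O)O | intermediate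
43 | CNP0267443.2 | C=C(C)[C@H]1CC[C@H]([C@H]2CC/C(=C/CC/C=C3/CC[C@H]([C@H]4CC[C@@H](C(=C)C)[C@@H]4O)OC3)CO2)[C@H]1O | target

**Step count and risk**

Total step count: 23. Longest linear sequence: 16 steps (1, 2, 4, 11–23).

Steps most likely to fail:

1. Step 19 (proposed new method). The azaenolate may transfer a proton to, or attack phosphorus of, the vinylphosphonium salt instead of adding to its β-carbon. Alkene geometry may also erode if the betaine is not fully deprotonated before formaldehyde arrives. Fallback with known chemistry, setting out from 15: metalate with LiN(iPr)2 and alkylate with ethylene oxide to the hydroxypropyl hydrazone F1. Convert it into the iodide F2 (I2, PPh3, imidazole) and then into the phosphonium iodide F3 (PPh3, MeCN, 70 °C). Deprotonation with n-BuLi gives ylide 35, where the route is rejoined; the classical three-component β-oxido ylide procedure with 33, PhLi and 27 then leads to 38.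

2. Step 17 (proposed new method). The same addition may fail, and in addition the ylide may enolise aldehyde 26 instead of adding to it. Fallback with known chemistry, setting out from 24: alkylate the azaenolate with triethylsilyl glycidyl ether to the secondary alcohol F4 and oxidise it (Dess–Martin periodinane) to the α-silyloxy ketone F5. An alkoxy-directed (Z)-selective Wittig reaction with the ylide from (4,4-dimethoxybutyl)triphenylphosphonium bromide (KN(SiMe3)2, THF, −78 °C) gives the triethylsilyl ether F6. Selective removal of the primary triethylsilyl group (PPTS, MeOH, 0 °C) returns to the route at 32.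

3. Step 23. Ring closure may take the allylic-shift pathway (attack at the olefinic carbon), or the secondary hydroxyls may be activated as well, leading to elimination or wrong ethers. Fallback, setting out from 41 and arriving directly at 43: redox-condensation cyclodehydration (PPh3, diisopropyl azodicarboxylate, toluene, 0 °C). This activates only the primary allylic hydroxyls and lets each C2 hydroxyl close its ring without an isolated halide; it makes no new compound.

Further compounds
F1 | step 19 | (4E)-4-(2,2-dimethylhydrazinylidene)-4-[(1R,2S,3S)-2-[(tert-butyldimethylsilyl)oxy]-3-(prop-1-en-2-yl)cyclopentyl]butan-1-ol | OCCC/C(=N\N(C)C)[C@H]1CC[C@@H](C(=C)C)[C@@H]1O[Si](C)(C)C(C)(C)C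
F2 | step 19 | the corresponding primary iodide | ICCC/C(=N\N(C)C)[C@H]1CC[C@@H](C(=C)C)[C@@H]1O[Si](C)(C)C(C)(C)C
F3 | step 19 | the corresponding triphenylphosphonium iodide | [I-].c1ccccc1[P+](c1ccccc1)(c1ccccc1)CCC/C(=N\N(C)C)[C@H]1CC[C@@H](C(=C)C)[C@@H]1O[Si](C)(C)C(C)(C)C
F4 | step 17 | (5E)-5-(2,2-dimethylhydrazinylidene)-5-[(1R,2S,3R)-2-[(tert-butyldimethylsilyl)oxy]-3-(prop-1-en-2-yl)cyclopentyl]-1-[(triethylsilyl)oxy]pentan-2-ol (both carbinol epimers, oxidised next) | CC[Si](CC)(CC)OCC(O)CC/C(=N\N(C)C)[C@H]1CC[C@H](C(=C)C)[C@@H]1O[Si](C)(C)C(C)(C)C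
F5 | step 17 | the corresponding pentan-2-one (α-silyloxy ketone) | CC[Si](CC)(CC)OCC(=O)CC/C(=N\N(C)C)[C@H]1CC[C@H](C(=C)C)[C@@H]1O[Si](C)(C)C(C)(C)C
F6 | step 17 | triethylsilyl ether of 32 | COC(OC)CC/C=C(\CO[Si](CC)(CC)CC)CC/C(=N\N(C)C)[C@H]1CC[C@H](C(=C)C)[C@@H]1O[Si](C)(C)C(C)(C)C
F0 | step 23 | none | none
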